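I followed the coupling partner.

| flask | substrate | solid reagent | remark | time |
|---|---|---|---|---|
| Saturday's | 0.085 M (fed, over 80 s) | 2 equiv | run made earlier |  |
| Monday's | 0.34 M (fed, over 80 s) | 2 equiv | run made earlier |  |
| flask | 0.17 M (fed, over 80 s) | 2.00 equiv |  | 20 h |

- Saturday's (time / h: intermediate A / %, target / %): 0.250: 38, 0; 0.833: 56, 2; 2.50: 45, 21; 8.00: 25, 43; 25.0: 17, 52
- Monday's (time / h: intermediate A / %, target / %): 0.250: 39, 0; 0.833: 63, 2; 2.50: 53, 15; 8.00: 13, 49; 25.0: 5, 59

(scatter of a reading: 1.5 percentage points)

- the moment within 20 h at which there is most intermediate A
- the amount of intermediate A, in percent of the substrate charged, at that time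
- earliest time at which at least nineteen twentieths of that best amount are there
- latest time at which they still are

- given per volume of solution although it is solid: solid reagent
- the earlier runs were read with a standard deviation of 1.5 percentage points
- reactions considered so far: substrate -> intermediate A; coupling partner + intermediate A <-> intermediate B; coupling partner + intermediate B <-> intermediate C; intermediate C -> target; target <-> isomer of the product; solid reagent <-> coupling partner
- at the start none of the solid reagent is in solution

In each flask substrate turned into intermediate A, which took up one coupling partner to give intermediate B and a second to give intermediate C; intermediate C gave target, which exchanged with isomer of the product, and the partner came from the dissolving solid reagent. For this flask I got 100% as the equivalents of solid reagent divided by two, and I called this the reach, the largest share of the charged substrate that can end as target plus isomer of the product. That left 0% of this flask's charge short of them, so the reach gave no floor under intermediate A, and as my own estimate I expected this flask's reading at 0.833 h to lie near the readings of that time, Saturday's 56% and Monday's 63%.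

The forecast, reasoning that “the true peak falls after the 0.83 h sample”, gave 61% at 1.2 h, with the window asked for running from 0.75 h to 1.7 h.

The flask gave 58.9% at 0.918 h, with that window running from 0.600 h to 1.39 h, so the amount agreed with the forecast, while each of the times came earlier than forecast.

    substrate → intermediate A (k = 0.0430 min⁻¹)
    coupling partner + intermediate A ⇌ intermediate B (K = 4.80 M⁻¹, k = 2.60 M⁻¹ min⁻¹)
    coupling partner + intermediate B ⇌ intermediate C (K = 6.60 M⁻¹, k = 0.350 M⁻¹ min⁻¹)
    intermediate C → target (k = 0.0350 min⁻¹)
    target ⇌ isomer of the product (K = 0.590, k = 0.150 min⁻¹)
    solid reagent ⇌ coupling partner, rate k6*(cs6 - [coupling partner]) while solid is left; crystals form when [coupling partner] > cs6 (solubility = 0.110 M, k = 0.0510 min⁻¹)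

At 200 h this flask held 97.5% as target plus isomer of the product, under its reach of 100%. The same reckoning on the neighbouring flask with 0.500 equiv of solid reagent gave a reach of 25.0%, which made the coupling partner the limiting reagent and left 75.0% of the charge short of those two. At 20.0 h that neighbour held 21.5% as target plus isomer of the product, and 75.8% stood as intermediate A.

All runs come from a simulation for substances that don't exist, noise included.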